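**Retrosynthetic overview**
- The only stereocentre, the (R)-carbinol, comes last, by enantioselective 1,2-reduction of the isopropenyl ketone ArCH2–CO–C(CH3)=CH2.
- Key C–C disconnection: ArCH2–C(=O). The o-quinone methide of the fully assembled bis-phloroglucinol (electrophilic CH2) is joined to methacrolein, which a thiazolylidene carbene turns into an acyl anion (Breslow intermediate). Two carbons that are both electrophilic by nature are coupled.
- That o-quinone methide comes from the Mannich base of the methylene-bridged dimer, which comes from the ring B o-quinone methide plus phlorobutyrophenone.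
- Ring B comes from selective 4-O-methylation of 3-methylphloracetophenone.
- No ring is constructed. Both benzene rings are bought as phloroglucinol ketones and elaborated in the order ring B, then ring A attached, then the side chain on ring A.

Assumption: 3-methylphloracetophenone, phlorobutyrophenone and methacrolein are taken as purchasable, and the target configuration read from the SMILES is (R).

**Step 1**
Reactants: 1 1-(2,4,6-trihydroxy-3-methylphenyl)ethan-1-one
Product: 2 1-(2,6-dihydroxy-4-methoxy-3-methylphenyl)ethan-1-one (ring B)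
Conditions: Me2SO4 (1.0 equiv), K2CO3 (1.0 equiv), acetone, 0 °C to rt
Reagents that add atoms: dimethyl sulfate, COS(=O)(=O)OC
Why: Williamson O-methylation; the 4-OH para to the acetyl group is the most acidic hydroxyl and the only one not hydrogen-bonded to the carbonyl, so one equivalent of base and electrophile alkylates it selectively.

**Step 2**
Reactants: 2 1-(2,6-dihydroxy-4-methoxy-3-methylphenyl)ethan-1-one; 3 1-(2,4,6-trihydroxyphenyl)butan-1-one (phlorobutyrophenone)
Product: 6 1-{3-[(3-acetyl-2,4-dihydroxy-6-methoxy-5-methylphenyl)methyl]-2,4,6-trihydroxyphenyl}butan-1-one (bridged dimer), via ring B Mannich base hydroiodide 4 (not isolated), via ring B o-quinone methide 5 (not isolated)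
Conditions: [Me2N=CH2]I (1.0 equiv), MeCN, 0 °C to rt, 2 h; then 3 (3 equiv), NaOAc (1.1 equiv), 1,4-dioxane, 80 °C
Reagents that add atoms: Eschenmoser's salt (N,N-dimethylmethylideneammonium iodide), C=[N+](C)C.[I-]
Why: Mannich aminomethylation at the only free ring carbon of 2, then E1cB loss of dimethylamine to o-quinone methide 5, which is trapped at carbon by phloroglucinol 3 (Michael-type Friedel–Crafts alkylation, the usual entry to unsymmetrical methylene-bis-acylphloroglucinols); the excess of 3 suppresses double alkylation, and 4 and 5 have no free ring carbon so they cannot self-condense.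

**Step 3**
Reactants: 6 1-{3-[(3-acetyl-2,4-dihydroxy-6-methoxy-5-methylphenyl)methyl]-2,4,6-trihydroxyphenyl}butan-1-one
Product: 7 1-{3-[(3-acetyl-2,4-dihydroxy-6-methoxy-5-methylphenyl)methyl]-5-[(dimethylamino)methyl]-2,4,6-trihydroxyphenyl}butan-1-one
Conditions: [Me2N=CH2]I (1.1 equiv), MeCN, 0 °C to rt; cold aq NaHCO3 (1.0 equiv), product collected and used at once
Reagents that add atoms: Eschenmoser's salt (N,N-dimethylmethylideneammonium iodide), C=[N+](C)C.[I-]
Why: Mannich reaction of the preformed iminium salt at the single remaining nucleophilic ring carbon of 6 (ring B is fully substituted), run cold so that the Mannich base does not yet lose amine.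

**Step 4** (key step)
Reactants: 7 1-{3-[(3-acetyl-2,4-dihydroxy-6-methoxy-5-methylphenyl)methyl]-5-[(dimethylamino)methyl]-2,4,6-trihydroxyphenyl}butan-1-one; 8 methacrolein (2-methylprop-2-enal)
Product: 11 1-{3-[(3-acetyl-2,4-dihydroxy-6-methoxy-5-methylphenyl)methyl]-5-butanoyl-2,4,6-trihydroxyphenyl}-3-methylbut-3-en-2-one, via trimethylammonium iodide 9 (not isolated), via ring A o-quinone methide 10 (not isolated)
Conditions: MeI (1.0 equiv), MeCN, rt, 2 h; then 3-benzyl-5-(2-hydroxyethyl)-4-methylthiazolium chloride (30 mol %), Et3N (2.5 equiv), 8 (3 equiv, slow addition), DMF, 40 °C, N2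
Reagents that add atoms: none
Why: Proposed new method: base converts ammonium salt 9 into o-quinone methide 10 by E1cB loss of NMe3 while the thiazol-2-ylidene turns methacrolein 8 into its Breslow intermediate, a methacryloyl anion equivalent whose carbinol carbon adds to the exocyclic CH2 of 10 (electrophilic like the aldehyde carbon it is joined to) before the adduct collapses to ketone 11 and free carbene; the closest known reaction types are the intermolecular Stetter reaction, thiazolium-derived acyl-anion additions to o-quinone methides made in situ and carbene-catalysed 1,6-acylation of p-quinone methides by aldehydes, and attack through the carbonyl carbon is expected because small N-alkyl thiazolylidenes are acyl-anion catalysts whereas homoenolate reactivity needs bulky N-aryl azolylidenes and is further disfavoured by the alpha-methyl group, while 10 has no free ring carbon and so cannot oligomerise.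

**Step 5**
Reactants: 11 1-{3-[(3-acetyl-2,4-dihydroxy-6-methoxy-5-methylphenyl)methyl]-5-butanoyl-2,4,6-trihydroxyphenyl}-3-methylbut-3-en-2-one
Product: 14 1-{3-[(3-acetyl-2,4-dihydroxy-6-methoxy-5-methylphenyl)methyl]-2,4,6-trihydroxy-5-[(2R)-2-hydroxy-3-methylbut-3-en-1-yl]phenyl}butan-1-one (target), via penta-O-trimethylsilyl ketone 12 (not isolated), via penta-O-trimethylsilyl alcohol 13 (not isolated)
Conditions: N,O-bis(trimethylsilyl)acetamide (8 equiv), CH2Cl2, rt, then evaporate; (S)-2-methyl-CBS-oxazaborolidine [(3aS)-1-methyl-3,3-diphenyltetrahydro-1H,3H-pyrrolo[1,2-c][1,3,2]oxazaborole] (30 mol %), catecholborane (2 equiv), toluene, −78 °C; then MeOH, 10 % aq citric acid, rt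
Reagents that add atoms: none
Why: Corey–Bakshi–Shibata reduction after transient silylation (which makes the polyphenol toluene-soluble and keeps acidic OH groups away from borane and catalyst); the sp2, alpha-branched isopropenyl group acts as the large substituent, so the (S)-catalyst delivers hydride to the Si face and gives the (R)-allylic alcohol, while the hindered di-ortho-silyloxy aryl ketones and the alkene do not react with catecholborane at −78 °C and methanolic citric acid removes the TMS groups.

**Compound list**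
1 | 1-(2,4,6-trihydroxy-3-methylphenyl)ethan-1-one | CC(=O)c1c(O)cc(O)c(C)c1O | starting material
2 | 1-(2,6-dihydroxy-4-methoxy-3-methylphenyl)ethan-1-one | CC(=O)c1c(O)cc(OC)c(C)c1O | intermediate
3 | 1-(2,4,6-trihydroxyphenyl)butan-1-one | CCCC(=O)c1c(O)cc(O)cc1O | starting material
4 | 1-{3-[(dimethylamino)methyl]-2,6-dihydroxy-4-methoxy-5-methylphenyl}ethan-1-one hydroiodide | CC(=O)c1c(O)c(C[NH+](C)C)c(OC)c(C)c1O.[I-] | intermediate
5 | 2-acetyl-3-hydroxy-5-methoxy-4-methyl-6-methylidenecyclohexa-2,4-dien-1-one | C=C1C(=O)C(C(C)=O)=C(O)C(C)=C1OC | intermediate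
6 | 1-{3-[(3-acetyl-2,4-dihydroxy-6-methoxy-5-methylphenyl)methyl]-2,4,6-trihydroxyphenyl}butan-1-one | CCCC(=O)c1c(O)cc(O)c(Cc2c(O)c(C(C)=O)c(O)c(C)c2OC)c1O | intermediate
7 | 1-{3-[(3-acetyl-2,4-dihydroxy-6-methoxy-5-methylphenyl)methyl]-5-[(dimethylamino)methyl]-2,4,6-trihydroxyphenyl}butan-1-one | CCCC(=O)c1c(O)c(CN(C)C)c(O)c(Cc2c(O)c(C(C)=O)c(O)c(C)c2OC)c1O | intermediate
8 | methacrolein (2-methylprop-2-enal) | CC(=C)C=O | starting material
9 | {3-[(3-acetyl-2,4-dihydroxy-6-methoxy-5-methylphenyl)methyl]-5-butanoyl-2,4,6-trihydroxyphenyl}-N,N,N-trimethylmethanaminium iodide | CCCC(=O)c1c(O)c(C[N+](C)(C)C)c(O)c(Cc2c(O)c(C(C)=O)c(O)c(C)c2OC)c1O.[I-] | intermediate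
10 | 4-[(3-acetyl-2,4-dihydroxy-6-methoxy-5-methylphenyl)methyl]-2-butanoyl-3,5-dihydroxy-6-methylidenecyclohexa-2,4-dien-1-one | C=C1C(=O)C(C(=O)CCC)=C(O)C(Cc2c(O)c(C(C)=O)c(O)c(C)c2OC)=C1O | intermediate
11 | 1-{3-[(3-acetyl-2,4-dihydroxy-6-methoxy-5-methylphenyl)methyl]-5-butanoyl-2,4,6-trihydroxyphenyl}-3-methylbut-3-en-2-one | C=C(C)C(=O)Cc1c(O)c(Cc2c(O)c(C(C)=O)c(O)c(C)c2OC)c(O)c(C(=O)CCC)c1O | intermediate
12 | pentakis(trimethylsilyl) ether of 11 (all five phenolic OH as OSiMe3) | C=C(C)C(=O)Cc1c(O[Si](C)(C)C)c(Cc2c(O[Si](C)(C)C)c(C(C)=O)c(O[Si](C)(C)C)c(C)c2OC)c(O[Si](C)(C)C)c(C(=O)CCC)c1O[Si](C)(C)C | intermediate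
13 | pentakis(trimethylsilyl) ether of 14 (all five phenolic OH as OSiMe3, free (R)-carbinol) | C=C(C)[C@H](O)Cc1c(O[Si](C)(C)C)c(Cc2c(O[Si](C)(C)C)c(C(C)=O)c(O[Si](C)(C)C)c(C)c2OC)c(O[Si](C)(C)C)c(C(=O)CCC)c1O[Si](C)(C)C | intermediate
14 | 1-{3-[(3-acetyl-2,4-dihydroxy-6-methoxy-5-methylphenyl)methyl]-2,4,6-trihydroxy-5-[(2R)-2-hydroxy-3-methylbut-3-en-1-yl]phenyl}butan-1-one | C=C(C)[C@H](O)Cc1c(O)c(Cc2c(O)c(C(C)=O)c(O)c(C)c2OC)c(O)c(C(=O)CCC)c1O | target

**Step count and risks**

Total step count: 5. Longest linear sequence: 5 steps (1 → 2 → 6 → 7 → 11 → 14); 3 and 8 enter as purchased partners.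

Step 4 is the most likely to fail. The Breslow intermediate of an enal can react through its beta-carbon (homoenolate path, giving a seven-membered lactone or a saturated chain), and methacrolein can self-condense. The fallback keeps the same bond and the same polarity reversal but changes the d1 reagent to a nitronate. It sets out from 9 (made from 7 as in step 4). Treating 9 with 2-methyl-3-nitroprop-1-ene (from methallyl chloride and NaNO2) and DBU in MeCN at rt lets the nitronate add through carbon to o-quinone methide 10. This gives 1-{3-[(3-acetyl-2,4-dihydroxy-6-methoxy-5-methylphenyl)methyl]-2,4,6-trihydroxy-5-(3-methyl-2-nitrobut-3-en-1-yl)phenyl}butan-1-one F1. A reductive Nef reaction (aqueous TiCl3, NH4OAc buffer, THF, rt) then converts F1 into ketone 11, where the route resumes.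

Step 5 is the second risk. The bulky silylated benzyl group may compete with isopropenyl as the large substituent and erode the ee, and the benzylic ketone may partly silylate as its dienol ether. The fallback replaces asymmetric reduction by reduction plus resolution and sets out from 11. Luche reduction (NaBH4, CeCl3·7H2O, MeOH, −40 °C; the chelated aryl ketones are inert) gives racemic 1-{3-[(3-acetyl-2,4-dihydroxy-6-methoxy-5-methylphenyl)methyl]-2,4,6-trihydroxy-5-(2-hydroxy-3-methylbut-3-en-1-yl)phenyl}butan-1-one F2. Kinetic resolution with Burkholderia cepacia lipase and vinyl acetate in t-BuOMe at 30 °C acetylates the (S)-enantiomer (Kazlauskas rule, CH2Ar as the large group) to (2S)-1-{3-[(3-acetyl-2,4-dihydroxy-6-methoxy-5-methylphenyl)methyl]-5-butanoyl-2,4,6-trihydroxyphenyl}-3-methylbut-3-en-2-yl acetate F3. F3 is removed by chromatography and the unreacted (R)-alcohol is 14, where the route ends. The yield is at most 50 % unless F3 is saponified, reoxidised and recycled.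

Step 2 is the third risk. The telescoped Mannich base may release the quinone methide sluggishly at 80 °C, or the bridge may scramble on heating. The fallback uses an isolable, base-triggered precursor and sets out from 2. Three-component sulfonylmethylation (paraformaldehyde, sodium 4-methylbenzenesulfinate, HCO2H/H2O, rt) gives crystalline 1-{2,6-dihydroxy-4-methoxy-3-methyl-5-[(4-methylbenzenesulfonyl)methyl]phenyl}ethan-1-one F4. Stirring F4 with 3 (3 equiv) and K2CO3 in MeCN at rt releases o-quinone methide 5, which is trapped by 3 to give 6, where the route resumes.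

**Further compounds**
F1 | step 4 | 1-{3-[(3-acetyl-2,4-dihydroxy-6-methoxy-5-methylphenyl)methyl]-2,4,6-trihydroxy-5-(3-methyl-2-nitrobut-3-en-1-yl)phenyl}butan-1-one (racemic) | C=C(C)C(Cc1c(O)c(Cc2c(O)c(C(C)=O)c(O)c(C)c2OC)c(O)c(C(=O)CCC)c1O)[N+](=O)[O-]
F2 | step 5 | racemic 1-{3-[(3-acetyl-2,4-dihydroxy-6-methoxy-5-methylphenyl)methyl]-2,4,6-trihydroxy-5-(2-hydroxy-3-methylbut-3-en-1-yl)phenyl}butan-1-one | C=C(C)C(O)Cc1c(O)c(Cc2c(O)c(C(C)=O)c(O)c(C)c2OC)c(O)c(C(=O)CCC)c1O
F3 | step 5 | (2S)-1-{3-[(3-acetyl-2,4-dihydroxy-6-methoxy-5-methylphenyl)methyl]-5-butanoyl-2,4,6-trihydroxyphenyl}-3-methylbut-3-en-2-yl acetate | C=C(C)[C@@H](OC(C)=O)Cc1c(O)c(Cc2c(O)c(C(C)=O)c(O)c(C)c2OC)c(O)c(C(=O)CCC)c1O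
F4 | step 2 | 1-{2,6-dihydroxy-4-methoxy-3-methyl-5-[(4-methylbenzenesulfonyl)methyl]phenyl}ethan-1-one | CC(=O)c1c(O)c(CS(=O)(=O)c2ccc(C)cc2)c(OC)c(C)c1O
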